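The numbers of this flask belong to no real substance.

At early times the solid substrate has two ways out, dimerisation and dissolution, and I asked how the charge divides between them.

    2 solid substrate → homo dimer (k1 = 0.0438 M⁻¹ s⁻¹)
    dissolved substrate + reagent ⇌ product (K2 = 0.56 M⁻¹, k2 = 0.0252 M⁻¹ s⁻¹)
    solid substrate ⇌ dissolved substrate, rate k3*(cs3 - [dissolved substrate]) while solid is left; crystals form when [dissolved substrate] > cs3 (cs3 = 0.26 M, k3 = 0.0129 s⁻¹)

solid substrate 0.50 M; reagent 1.20 equiv; time 5.0 min

- percent here means solid substrate units held: one homo dimer counts as two
- a step written with two of one species runs at k times the square of its concentration and takes two of it each time
- solid substrate is a solid; its amount is given per volume of the solution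
- at the start none of the solid substrate is in solution
- dissolved substrate means what is dissolved; the solid is not counted in it
- run time (flask): 5.0 min

1. how much product there is at 5.0 min, in percent of the solid substrate charged
2. concentration of dissolved substrate in solution at 5.0 min, in percent of saturation

I began with the empty solution. There the solid substrate went to homo dimer at 1.31 M min⁻¹ and into solution at 0.201 M min⁻¹, so dimerisation ran faster by a selectivity factor of 6.52. Dividing the rates removes time, and my first guess was that a steady 13.3% of the charge dissolved. I distrusted this at once: the factor goes with the square of c(solid substrate), so it must fall as the solid is used.

Setting the rates equal gave 0.196 M. This is the crossover concentration, the c(solid substrate) at which dimerisation and dissolution into an empty solution take solid equally fast. Against an empty solution, dimerisation leads above it and dissolution below it, so I took the amount reaching solution to be about this concentration, 39.1% of the charge. Two objections remained. Some solid dissolves above the crossover, which raises the figure, while dissolved substrate slows its own passage, which lowers it. They pull opposite ways, so I kept the figure. It lies below saturation, so I expected no crystals.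

But dissolved substrate does not stay as it is. Its half-life by the forward reagent step, 0.76 min, is short against the 5.0 min run, so I assumed balance, with product equal to 0.34 times c(dissolved substrate). That split gave c(dissolved substrate) = 0.146 M, or 56.3% of saturation, and product 0.0492 M, or 9.84% of the charge. The reagent would lose 8.20% of itself, a small correction that I let stand.

The forecast gave 9% and 56%, holding that “the dissolved substrate never reaches saturation”.

The flask gave 10.0% of product. Its dissolved substrate stood at 62.8% of saturation. At 5.00 min the flask held dissolved substrate 32.6% and product 10.0%, together 42.6% of the charge against the crossover's 39.1%. No reagent enters the crossover concentration, so for the neighbour flask with 4.80 equiv of reagent I kept it and scaled the balance to 1.34. This gives product 22.4% of the charge, and that neighbour flask gave 24.7%.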